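# Proposed total synthesis of CNP0122760.1 (compound 47)

## Analysis of the target

The target (47) joins two halves through a –CH2CH2– link: a cis-fused 1,4,4a,7,8,8a-hexahydronaphthalene (ring A: C4a–C5–C6–C7–C8–C8a; ring B: C1–C2–C3–C4–C4a–C8a) bonded at C2, and a 1,2-dioxane (O1'–O2'–C3'–C4'–C5'–C6') bonded at C6'. Ring A holds a trisubstituted C5=C6 alkene (methyl on C6). Ring B holds the gem-dimethyl quaternary carbon C1 and a tetrasubstituted C2=C3 alkene (methyl on C3). There are five stereocentres in two sets that cannot influence each other: the cis ring-fusion pair C4a (R)/C8a (S), and in the peroxide half the tertiary peroxy carbon C6' (R), the secondary peroxy carbon C3' (R) and the α-carbon of the propanoic acid (R). The peroxy oxygen on C3' and the α-methyl group are anti when C4'–C3'–Cα–CO2H is drawn as a zigzag.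

Once the O–O bond is present, hydride reagents, phosphines, dissolving metals and heterogeneous hydrogenation are excluded. The acid is a β-peroxy carbonyl compound, which can open by E1cB under base and epimerise at Cα. Both alkenes, the tetrasubstituted one most of all, are sensitive to strong acid and electrophiles. The hard points are the cis fusion beside the quaternary C1, a tetrasubstituted alkene in a fixed position, a configurationally defined tertiary C–OO centre, and the late union of two fragile halves.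

The plan rests on ring A. A cyclohexene whose C5=C6 alkene lies beside the vicinal cis pair C4a/C8a is a Diels–Alder retron. C4a, C5, C6 and C7 come from a 2-methyl-4-alkylbutadiene, C8 and C8a from an acrylate, and the acrylate carbonyl carbon is the atom that becomes C1.

## Retrosynthetic reasoning

**Carboxyl group (47 ⇒ 46 ⇒ 45).** The acid is carried as a silyl-protected primary alcohol and oxidised last. A β-peroxy ester would be exposed to E1cB ring opening in every basic step of the endgame; the protected alcohol has no acidic C–H next to the peroxide.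

**Linker (45 ⇒ 44 ⇒ 26 + 42).** The bond between the two linker carbons is cut as an alkene, made by Wittig olefination of phosphonium salt 26 with aldehyde 42 and then saturated. This cut separates the two stereochemical sets completely. The aldehyde sits on the quaternary C6', so it cannot enolise or fragment. The forward reduction must spare the O–O bond and the two ring alkenes, hence a metal-free concerted transfer of H2 to the only disubstituted alkene.

**C2 one-carbon arm (26 ⇒ 25 ⇒ 24 ⇒ 23 ⇒ 21).** The exocyclic carbon on C2 is traced through alcohol 25 and ester 24 to enol triflate 23, and this to ketone 21. Ketone 21 can enolise only towards C3, because C1 is quaternary, so the position of the tetrasubstituted alkene is decided by the structure. The C3 methyl stereocentre is erased here, so its configuration never needs control.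

**Ring B (21 ⇒ 20 ⇒ 19).** Ring B is opened at C1–C2. A tertiary radical at C1, generated from an isopropenyl group by hydrogen-atom transfer, adds to an aldehyde at C2. This one bond creates the quaternary gem-dimethyl carbon and the ring, and it uses exactly the two handles a Diels–Alder adduct provides on neighbouring cis carbons.

**Functional-group adjustment (19 ⇒ 18 ⇒ 17 ⇒ 16 ⇒ 15 ⇒ 14).** The isopropenyl group comes from the acyl group of imide 14 through Weinreb amide 15 and methyl ketone 16. The aldehyde comes from the silyl ether. The forward steps must not epimerise C8a, which is α to a carbonyl until the methylenation.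

**Ring A (14 ⇒ 9 + 13).** C4a–C8a and C7–C8 are cut together, giving diene 9 and acrylimide 13. Both ring-fusion centres are then set in one step under auxiliary control, with the alkene already at C5=C6 and the acyl carbon placed to become C1.

**Diene and dienophile (9 ⇒ 4 + 7; 4 ⇐ 1; 7 ⇐ 5; 13 ⇐ 10 + 11).** The diene is cut at the sp3–sp2 bond (Negishi coupling of the zinc reagent from iodide 4 with dienyl iodide 7), which fixes the E geometry the endo rule needs. Iodide 4 comes from hydroxy ester 1, iodide 7 from enyne 5, and 13 from oxazolidinone 10 and acid chloride 11.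

**Dioxane (42 ⇒ 41 ⇒ 40 ⇒ 39).** The aldehyde carbon is revealed by glycol cleavage of 41. The ring is opened at O2'–C3' (SN2 attack of a tertiary hydroperoxide on a secondary mesylate, inversion). The tertiary C–OO bond of 40 comes from invertive opening of trisubstituted epoxide 39 at its tertiary carbon. Each C–O stereocentre is thus made by a stereospecific substitution on a centre set by a reliable asymmetric reaction.

**Acyclic chain (39 ⇒ 38 ⇒ 37 ⇒ 36 ⇒ 35 ⇒ 34 ⇒ 31 + 32; 31 ⇐ 29 ⇐ 28 ⇐ 27).** Epoxide 39 comes from allylic alcohol 38 by Sharpless epoxidation. The hydroxy/methyl pair comes from syn aldol 34 (aldehyde 31 plus propionimide 32); the later inversion at the carbinol carbon turns syn into the required anti. Aldehyde 31 is a degradation product of geraniol (27), which supplies the (E)-trisubstituted allylic alcohol unit unchanged.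

## Alternatives that were turned down

**Alternative 1: anionic oxy-Cope from a bicyclo[2.2.2]octenol.** The disconnection is C4–C4a of ring B, by a [3,3] shift. The potassium alkoxide of alcohol A2 (isopropenyl group syn to the etheno bridge) would rearrange: the isopropenyl CH2 bonds to the ring alkene carbon, the carbinol–bridgehead bond breaks, and the C2=C3 enolate is trapped as enol triflate A1.
- For: A1 is the same compound as 23 and would be reached in roughly a third of the steps. The concerted shift transmits the bridgehead configuration to C4a and C8a and guarantees cis fusion. The enolate regiochemistry is fixed by the mechanism. On step economy to the triflate this alternative is clearly stronger.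
- Against: A2 requires 1,2-addition of an isopropenyl metal to ketone A3, whose carbonyl is flanked by a methyl-bearing bridgehead and a gem-dimethyl carbon, with the right facial sense. A3 must be a single enantiomer, and a cycloaddition of a 6,6-dimethylcyclohexadienone with an ethylene equivalent has no dependable asymmetric version, so a resolution would be needed.
- Comparison: the chosen route is longer, but absolute configuration comes from a recoverable auxiliary in a reaction whose sense is predictable, and it avoids the hindered carbonyl addition.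

**Alternative 2: cationic bicyclisation of an acyclic triene.** C4a–C8a and C1–C2 are cut in one cascade. Ionisation of tertiary allylic alcohol A5 gives an allyl cation. The prenyl alkene attacks it to close ring A, and the resulting C1 cation is captured by the alkene carrying the allylic acetate to close ring B. Proton loss from C2 gives allylic acetate A4.
- For: both rings and the quaternary carbon form in one step from a linear terpenoid precursor. A4 already carries the C2 carbon at the right oxidation level, two steps from the phosphonium salt. No other plan is as short.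
- Against: the allyl cation is planar, so absolute configuration would need a chiral acid working on an unbiased substrate. The cis relationship at C4a/C8a is not enforced. The second closure uses an alkene deactivated by its allylic acetate and competes with elimination and solvent capture of the terpinyl-type cation. Several proton-loss regiochemistries are open.
- Comparison: the chosen Diels–Alder gives up this brevity for three controlled selectivities (face, endo, regiochemistry) in one well-understood step.

**Alternative 3: dienone Diels–Alder onto a finished ring B.** C4a–C5 and C8–C8a are cut. The unsubstituted double bond of dienone A7 would react endo with silyloxydiene A8 under a chiral oxazaborolidinium Lewis acid to give ketone A6.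
- For: ring B arrives complete, with C1, the C2=C3 alkene and the C2 carbon. The asymmetric step is catalytic and the plan is convergent. On these points it is stronger than the chosen route.
- Against: the dienophile carbon that becomes C8a is neopentyl, so the cycloaddition is slow. A6 has the wrong oxidation pattern: a C4 ketone conjugated to C2=C3 must be removed without moving that alkene or epimerising C4a, and the ring A alkene must be shifted from C6=C7 to C5=C6 with loss of the C5 silyloxy group. These redox corrections cost at least five steps, each with a regiochemical hazard.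
- Comparison: the chosen cycloaddition places the ring A alkene and every carbon at the correct oxidation level directly, and its later steps are constructive, not corrective.

Key step: step 7

## Route

Remark: the C2 carbinol configuration of 20 and the integrity of the C3 methyl centre in 18–21 are immaterial, because both carbons become sp2 in 23.

**Step 1**
Reactants: 1 methyl (S)-3-hydroxy-2-methylpropanoate
Product: 2 methyl (S)-3-[(tert-butyldimethylsilyl)oxy]-2-methylpropanoate
Conditions: TBSCl, imidazole, CH2Cl2, 0 °C → rt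
Reagents that add atoms: tert-butyldimethylsilyl chloride (TBSCl), CC(C)(C)[Si](C)(C)Cl
Why: Standard silylation of a primary alcohol; the ether must later survive organozinc, aluminium and Grignard reagents.

**Step 2**
Reactants: 2 methyl (S)-3-[(tert-butyldimethylsilyl)oxy]-2-methylpropanoate
Product: 3 (R)-3-[(tert-butyldimethylsilyl)oxy]-2-methylpropan-1-ol
Conditions: i-Bu2AlH (2.2 equiv), CH2Cl2, −78 → 0 °C; aq. sodium potassium tartrate
Reagents that add atoms: none
Why: Hydride reduction of the ester to the primary alcohol; the silyl ether is inert, and silyl migration is slow without base and would in any case only affect a centre that is erased later.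

**Step 3**
Reactants: 3 (R)-3-[(tert-butyldimethylsilyl)oxy]-2-methylpropan-1-ol
Product: 4 (S)-tert-butyl(3-iodo-2-methylpropoxy)dimethylsilane
Conditions: I2, PPh3, imidazole, CH2Cl2, 0 °C → rt
Reagents that add atoms: iodine, II
Why: Appel-type iodination of a primary alcohol through the alkoxyphosphonium ion; the stereocentre is not involved.

**Step 4**
Reactants: 5 2-methylbut-1-en-3-yne
Product: 7 (E)-1-iodo-3-methylbuta-1,3-diene, via dienylzirconocene chloride 6 (not isolated)
Conditions: Cp2Zr(H)Cl, THF, rt; then I2, 0 °C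
Reagents that add atoms: iodine, II
Why: Hydrozirconation adds Zr–H syn across the terminal alkyne, faster than across the 1,1-disubstituted alkene, with zirconium at the terminus; iodinolysis with retention gives the (E)-dienyl iodide, kept as a solution because it is volatile.

**Step 5**
Reactants: 4 (S)-tert-butyl(3-iodo-2-methylpropoxy)dimethylsilane; 7 (E)-1-iodo-3-methylbuta-1,3-diene
Product: 9 tert-butyl{[(2R,4E)-2,6-dimethylhepta-4,6-dien-1-yl]oxy}dimethylsilane, via alkylzinc iodide 8 (not isolated)
Conditions: Zn dust (1,2-dibromoethane/Me3SiCl activated), LiCl, THF, 40 °C; then 7, Pd(PPh3)4 (5 mol %), THF, rt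
Reagents that add atoms: none
Why: Negishi coupling: zinc inserts into the primary C–I bond and zerovalent palladium joins the sp3 zinc reagent to the alkenyl iodide with retention of the E geometry. The γ-silyloxy group does not eliminate from the zinc reagent.

**Step 6**
Reactants: 10 (R)-4-benzyloxazolidin-2-one; 11 acryloyl chloride
Product: 13 (R)-3-acryloyl-4-benzyloxazolidin-2-one, via N-bromomagnesium oxazolidinone 12 (not isolated)
Conditions: MeMgBr (1.0 equiv), THF, 0 °C; then 11, −78 °C
Reagents that add atoms: none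
Why: N-Acylation of the oxazolidinone as its bromomagnesium salt, which is less prone than the lithium salt to start anionic polymerisation of the acryloyl group.

**Step 7 (key step)**
Reactants: 9 tert-butyl{[(2R,4E)-2,6-dimethylhepta-4,6-dien-1-yl]oxy}dimethylsilane; 13 (R)-3-acryloyl-4-benzyloxazolidin-2-one
Product: 14 (R)-4-benzyl-3-{[(1S,2R)-2-{(2R)-3-[(tert-butyldimethylsilyl)oxy]-2-methylpropyl}-4-methylcyclohex-3-en-1-yl]carbonyl}oxazolidin-2-one
Conditions: 13 (1.5 equiv), Et2AlCl (1.4 equiv per 13), CH2Cl2, −78 °C; then 9, −78 → −40 °C; aq. HCl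
Reagents that add atoms: none
Why: This is an auxiliary-controlled Diels–Alder reaction, the closest known type being the Et2AlCl-promoted additions of N-acryloyloxazolidinones to isoprene and piperylene. Excess Et2AlCl should give the cationic two-point chelate of 13, which holds the imide carbonyls syn and the acryloyl group s-cis and lowers its LUMO, so that a concerted, asynchronous [4+2] addition can run at low temperature. Ring A closes in the cycloaddition itself, six-membered and suprafacial on both partners, with C7–C8 formed ahead of C4a–C8a and no separate cyclisation event. C8a (1S in 14) is controlled by the auxiliary: the (R)-benzyl group covers one face of the chelated dienophile and the diene adds to the other. C4a (2R in 14) is controlled relative to C8a by the endo orientation of the chelated carbonyl under the (E)-diene, which puts the C4 side chain and the acyl group cis. The step also needs regiocontrol, and the diene supplies it: the 2-methyl and 4-alkyl groups both raise the HOMO coefficient at the CH2 terminus, which bonds to the acrylate β-carbon. The remote methyl centre of 9 should have no influence and is destroyed later. The silyl ether is inert to Et2AlCl at this temperature.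

**Step 8**
Reactants: 14 (R)-4-benzyl-3-{[(1S,2R)-2-{(2R)-3-[(tert-butyldimethylsilyl)oxy]-2-methylpropyl}-4-methylcyclohex-3-en-1-yl]carbonyl}oxazolidin-2-one
Product: 15 (1S,2R)-2-{(2R)-3-[(tert-butyldimethylsilyl)oxy]-2-methylpropyl}-N-methoxy-N,4-dimethylcyclohex-3-ene-1-carboxamide
Conditions: MeNH(OMe)·HCl, AlMe3, CH2Cl2, −15 °C → rt; aq. HCl
Reagents that add atoms: N,O-dimethylhydroxylamine hydrochloride, CNOC.Cl
Why: Weinreb transamidation: the dimethylaluminium amide attacks the exocyclic imide carbonyl and releases the auxiliary for recovery, without base that could epimerise C8a.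

**Step 9**
Reactants: 15 (1S,2R)-2-{(2R)-3-[(tert-butyldimethylsilyl)oxy]-2-methylpropyl}-N-methoxy-N,4-dimethylcyclohex-3-ene-1-carboxamide
Product: 16 1-[(1S,2R)-2-{(2R)-3-[(tert-butyldimethylsilyl)oxy]-2-methylpropyl}-4-methylcyclohex-3-en-1-yl]ethan-1-one
Conditions: MeMgBr, THF, 0 °C; aq. NH4Cl
Reagents that add atoms: methylmagnesium bromide, C[Mg]Br
Why: Grignard addition to a Weinreb amide stops at the chelated tetrahedral intermediate and gives the methyl ketone on work-up; no free enolate is formed, so the cis arrangement should hold.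

**Step 10**
Reactants: 16 1-[(1S,2R)-2-{(2R)-3-[(tert-butyldimethylsilyl)oxy]-2-methylpropyl}-4-methylcyclohex-3-en-1-yl]ethan-1-one
Product: 17 tert-butyldimethyl{(2R)-2-methyl-3-[(1R,6S)-3-methyl-6-(prop-1-en-2-yl)cyclohex-2-en-1-yl]propoxy}silane
Conditions: Cp2TiMe2, toluene, 65 °C, dark
Reagents that add atoms: dimethyltitanocene Cp2TiMe2, C[Ti](C)(C1C=CC=C1)C1C=CC=C1
Why: Petasis methylenation through a titanium methylidene is non-basic, so the epimerisable ketone becomes the isopropenyl group without cis-to-trans equilibration at C8a.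

**Step 11**
Reactants: 17 tert-butyldimethyl{(2R)-2-methyl-3-[(1R,6S)-3-methyl-6-(prop-1-en-2-yl)cyclohex-2-en-1-yl]propoxy}silane
Product: 18 (2R)-2-methyl-3-[(1R,6S)-3-methyl-6-(prop-1-en-2-yl)cyclohex-2-en-1-yl]propan-1-ol
Conditions: Bu4NF, THF, 0 °C → rt
Reagents that add atoms: none
Why: Fluoride cleavage of the primary silyl ether; both alkenes are inert.

**Step 12**
Reactants: 18 (2R)-2-methyl-3-[(1R,6S)-3-methyl-6-(prop-1-en-2-yl)cyclohex-2-en-1-yl]propan-1-ol
Product: 19 (2R)-2-methyl-3-[(1R,6S)-3-methyl-6-(prop-1-en-2-yl)cyclohex-2-en-1-yl]propanal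
Conditions: Dess–Martin periodinane, NaHCO3, CH2Cl2, 0 °C → rt
Reagents that add atoms: none
Why: Buffered Dess–Martin oxidation to the aldehyde; epimerisation at the α-methyl centre would be of no consequence.

**Step 13**
Reactants: 19 (2R)-2-methyl-3-[(1R,6S)-3-methyl-6-(prop-1-en-2-yl)cyclohex-2-en-1-yl]propanal
Product: 20 (3R,4aR,8aS)-1,1,3,6-tetramethyl-1,2,3,4,4a,7,8,8a-octahydronaphthalen-2-ol (C2 epimers)
Conditions: Fe(acac)3 (20 mol %), PhSiH3 (2.5 equiv), EtOH/ethylene glycol (5:1), 60 °C
Reagents that add atoms: none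
Why: Hydrogen-atom-transfer-initiated radical cyclisation (Fe(acac)3/PhSiH3 alkene–carbonyl coupling): the iron hydride delivers H• to the CH2 terminus of the 1,1-disubstituted alkene in preference to the trisubstituted ring alkene, as in limonene-type substrates. The tertiary C1 radical closes ring B by 6-exo attack on the aldehyde carbon, and the alkoxy radical is reduced and protonated in the alcohol medium. The cis fusion is inherited from 19.

**Step 14**
Reactants: 20 (3R,4aR,8aS)-1,1,3,6-tetramethyl-1,2,3,4,4a,7,8,8a-octahydronaphthalen-2-ol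
Product: 21 (3R,4aR,8aS)-1,1,3,6-tetramethyl-3,4,4a,7,8,8a-hexahydronaphthalen-2(1H)-one
Conditions: Dess–Martin periodinane, NaHCO3, CH2Cl2, rt
Reagents that add atoms: none
Why: Oxidation of the hindered secondary alcohol converges both carbinol epimers on one ketone.

**Step 15**
Reactants: 21 (3R,4aR,8aS)-1,1,3,6-tetramethyl-3,4,4a,7,8,8a-hexahydronaphthalen-2(1H)-one
Product: 23 (4aR,8aS)-1,1,3,6-tetramethyl-1,4,4a,7,8,8a-hexahydronaphthalen-2-yl trifluoromethanesulfonate, via potassium enolate 22 (not isolated)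
Conditions: KN(SiMe3)2, THF, −78 °C; then PhNTf2, −78 → 0 °C
Reagents that add atoms: N-phenylbis(trifluoromethanesulfonimide) (PhNTf2), O=S(=O)(N(c1ccccc1)S(=O)(=O)C(F)(F)F)C(F)(F)F
Why: The ketone can enolise only towards C3 because C1 is quaternary, so deprotonation and O-triflation should give a single enol triflate and fix the tetrasubstituted C2=C3 alkene. The C3 stereocentre disappears here.

**Step 16**
Reactants: 23 (4aR,8aS)-1,1,3,6-tetramethyl-1,4,4a,7,8,8a-hexahydronaphthalen-2-yl trifluoromethanesulfonate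
Product: 24 methyl (4aR,8aS)-1,1,3,6-tetramethyl-1,4,4a,7,8,8a-hexahydronaphthalene-2-carboxylate
Conditions: Pd(OAc)2 (10 mol %), PPh3, CO (1 atm), MeOH, Et3N, DMF, 65 °C
Reagents that add atoms: carbon monoxide, [C-]#[O+]; methanol, CO
Why: Palladium-catalysed methoxycarbonylation of an enol triflate (oxidative addition, CO insertion, methanolysis); CO is small enough to insert at this hindered position, as with 2,6,6-trimethylcyclohexenyl triflates.

**Step 17**
Reactants: 24 methyl (4aR,8aS)-1,1,3,6-tetramethyl-1,4,4a,7,8,8a-hexahydronaphthalene-2-carboxylate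
Product: 25 [(4aR,8aS)-1,1,3,6-tetramethyl-1,4,4a,7,8,8a-hexahydronaphthalen-2-yl]methanol
Conditions: i-Bu2AlH (2.5 equiv), CH2Cl2, −78 → 0 °C; aq. sodium potassium tartrate
Reagents that add atoms: none
Why: 1,2-Reduction of the unsaturated ester to the allylic alcohol; the hindered tetrasubstituted alkene is not touched.

**Step 18**
Reactants: 25 [(4aR,8aS)-1,1,3,6-tetramethyl-1,4,4a,7,8,8a-hexahydronaphthalen-2-yl]methanol
Product: 26 {[(4aR,8aS)-1,1,3,6-tetramethyl-1,4,4a,7,8,8a-hexahydronaphthalen-2-yl]methyl}triphenylphosphonium bromide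
Conditions: Ph3P·HBr, MeOH, rt
Reagents that add atoms: triphenylphosphine hydrobromide, [Br-].c1ccc([PH+](c2ccccc2)c2ccccc2)cc1
Why: Acid-assisted SN1-type phosphonium salt formation, as practised for β-cyclogeraniol: the allylic alcohol ionises and triphenylphosphine captures the primary terminus of the allyl cation. The acid is too weak to protonate the ring A alkene.

**Step 19**
Reactants: 27 geraniol
Product: 28 tert-butyl{[(2E)-3,7-dimethylocta-2,6-dien-1-yl]oxy}dimethylsilane
Conditions: TBSCl, imidazole, CH2Cl2, rt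
Reagents that add atoms: tert-butyldimethylsilyl chloride (TBSCl), CC(C)(C)[Si](C)(C)Cl
Why: Silylation of the allylic alcohol; this group is later removed selectively beside a TBDPS ether.

**Step 20**
Reactants: 28 tert-butyl{[(2E)-3,7-dimethylocta-2,6-dien-1-yl]oxy}dimethylsilane
Product: 29 tert-butyl{[(2E)-5-(3,3-dimethyloxiran-2-yl)-3-methylpent-2-en-1-yl]oxy}dimethylsilane (racemic at the oxirane carbon)
Conditions: mCPBA (1.0 equiv), NaHCO3, CH2Cl2, −20 → 0 °C
Reagents that add atoms: 3-chloroperbenzoic acid (mCPBA), O=C(OO)c1cccc(Cl)c1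
Why: Prilezhaev epoxidation; the 6,7-alkene is the more electron-rich because the 2,3-alkene is deactivated by the allylic oxygen, as in other geranyl derivatives. The new centre is excised in step 21.

**Step 21**
Reactants: 29 tert-butyl{[(2E)-5-(3,3-dimethyloxiran-2-yl)-3-methylpent-2-en-1-yl]oxy}dimethylsilane
Product: 31 (4E)-6-[(tert-butyldimethylsilyl)oxy]-4-methylhex-4-enal, via vicinal diol 30 (not isolated)
Conditions: H5IO6, THF/H2O, 0 °C
Reagents that add atoms: none
Why: Periodic acid hydrates the epoxide and cleaves the glycol (Malaprade reaction), releasing the aldehyde and acetone; brief exposure at 0 °C should spare the silyl ether.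

**Step 22**
Reactants: 31 (4E)-6-[(tert-butyldimethylsilyl)oxy]-4-methylhex-4-enal; 32 (R)-4-benzyl-3-propionyloxazolidin-2-one
Product: 34 (R)-4-benzyl-3-{(2R,3S,6E)-8-[(tert-butyldimethylsilyl)oxy]-3-hydroxy-2,6-dimethyloct-6-enoyl}oxazolidin-2-one, via (Z)-dibutylboron enolate 33 (not isolated)
Conditions: 32, Bu2BOTf, i-Pr2NEt, CH2Cl2, 0 °C; then 31, −78 → 0 °C; H2O2, MeOH, pH 7 buffer
Reagents that add atoms: none
Why: Evans syn aldol: the (Z)-boron enolate reacts through a closed Zimmerman–Traxler transition state on the enolate face away from the benzyl group. The (R)-auxiliary gives the (2R,3S) adduct, setting the future Cα and, before inversion, the future C3'.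

**Step 23**
Reactants: 34 (R)-4-benzyl-3-{(2R,3S,6E)-8-[(tert-butyldimethylsilyl)oxy]-3-hydroxy-2,6-dimethyloct-6-enoyl}oxazolidin-2-one
Product: 35 (2S,3S,6E)-8-[(tert-butyldimethylsilyl)oxy]-2,6-dimethyloct-6-ene-1,3-diol
Conditions: LiBH4, MeOH (1 equiv), THF, 0 °C
Reagents that add atoms: none
Why: Borohydride reduction of the imide to the primary alcohol releases the auxiliary. Removing the carbonyl here is essential, because a β-mesyloxy carbonyl compound would eliminate in step 29.

**Step 24**
Reactants: 35 (2S,3S,6E)-8-[(tert-butyldimethylsilyl)oxy]-2,6-dimethyloct-6-ene-1,3-diol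
Product: 36 (2S,3S,6E)-8-[(tert-butyldimethylsilyl)oxy]-1-[(tert-butyldiphenylsilyl)oxy]-2,6-dimethyloct-6-en-3-ol
Conditions: TBDPSCl, imidazole, CH2Cl2, 0 °C
Reagents that add atoms: tert-butyldiphenylsilyl chloride (TBDPSCl), CC(C)(C)[Si](Cl)(c1ccccc1)c1ccccc1
Why: The bulky silyl chloride reacts at the primary hydroxyl only; this ether masks the future carboxyl carbon until the last two steps.

**Step 25**
Reactants: 36 (2S,3S,6E)-8-[(tert-butyldimethylsilyl)oxy]-1-[(tert-butyldiphenylsilyl)oxy]-2,6-dimethyloct-6-en-3-ol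
Product: 37 (2S,3S,6E)-8-[(tert-butyldimethylsilyl)oxy]-1-[(tert-butyldiphenylsilyl)oxy]-2,6-dimethyloct-6-en-3-yl methanesulfonate
Conditions: MsCl, Et3N, CH2Cl2, 0 °C
Reagents that add atoms: methanesulfonyl chloride, CS(=O)(=O)Cl
Why: Sulfonylation of the secondary alcohol with retention installs the leaving group for the later SN2 ring closure.

**Step 26**
Reactants: 37 (2S,3S,6E)-8-[(tert-butyldimethylsilyl)oxy]-1-[(tert-butyldiphenylsilyl)oxy]-2,6-dimethyloct-6-en-3-yl methanesulfonate
Product: 38 (2S,3S,6E)-1-[(tert-butyldiphenylsilyl)oxy]-8-hydroxy-2,6-dimethyloct-6-en-3-yl methanesulfonate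
Conditions: pyridinium p-toluenesulfonate (cat.), MeOH, rt
Reagents that add atoms: none
Why: Acid-catalysed methanolysis removes the primary allylic TBS ether far faster than the TBDPS ether; the mesylate is stable to these conditions.

**Step 27**
Reactants: 38 (2S,3S,6E)-1-[(tert-butyldiphenylsilyl)oxy]-8-hydroxy-2,6-dimethyloct-6-en-3-yl methanesulfonate
Product: 39 (2S,3S)-1-[(tert-butyldiphenylsilyl)oxy]-5-[(2R,3R)-3-(hydroxymethyl)-2-methyloxiran-2-yl]-2-methylpentan-3-yl methanesulfonate
Conditions: Ti(Oi-Pr)4 (10 mol %), D-(−)-diethyl tartrate (12 mol %), t-BuOOH, 4 Å molecular sieves, CH2Cl2, −20 °C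
Reagents that add atoms: tert-butyl hydroperoxide, CC(C)(C)OO
Why: Sharpless asymmetric epoxidation: with the D-(−)-tartrate a geraniol-type (E)-allylic alcohol gives the (2R,3R)-epoxide, the mirror image of the L-(+)-tartrate result. Reagent control should override the remote stereocentres.

**Step 28**
Reactants: 39 (2S,3S)-1-[(tert-butyldiphenylsilyl)oxy]-5-[(2R,3R)-3-(hydroxymethyl)-2-methyloxiran-2-yl]-2-methylpentan-3-yl methanesulfonate
Product: 40 (2S,3S,6S,7R)-1-[(tert-butyldiphenylsilyl)oxy]-6-hydroperoxy-7,8-dihydroxy-2,6-dimethyloctan-3-yl methanesulfonate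
Conditions: H2O2 (anhydrous, in Et2O, excess), H3PMo12O40 (5 mol %), Et2O, rt
Reagents that add atoms: hydrogen peroxide, OO
Why: Acid-catalysed perhydrolysis of a 2,3-epoxy alcohol: hydrogen peroxide opens the activated epoxide at the tertiary carbon, which carries positive charge best and is remote from the hydroxymethyl group, from the rear, so the C–OOH centre forms with inversion. The mesylate and silyl ether are inert.

**Step 29**
Reactants: 40 (2S,3S,6S,7R)-1-[(tert-butyldiphenylsilyl)oxy]-6-hydroperoxy-7,8-dihydroxy-2,6-dimethyloctan-3-yl methanesulfonate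
Product: 41 (1R)-1-[(3S,6R)-6-{(2S)-1-[(tert-butyldiphenylsilyl)oxy]propan-2-yl}-3-methyl-1,2-dioxan-3-yl]ethane-1,2-diol
Conditions: KOt-Bu (1.0 equiv), 18-crown-6, THF, 0 °C
Reagents that add atoms: none
Why: Intramolecular alkylation of a hydroperoxide by a secondary sulfonate (6-exo-tet, SN2): one equivalent of base deprotonates only the hydroperoxide, the most acidic OH, and the α-effect nucleophile displaces the mesylate with inversion. This turns the syn aldol relationship into the anti O/CH3 pair of the target.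

**Step 30**
Reactants: 41 (1R)-1-[(3S,6R)-6-{(2S)-1-[(tert-butyldiphenylsilyl)oxy]propan-2-yl}-3-methyl-1,2-dioxan-3-yl]ethane-1,2-diol
Product: 42 (3S,6R)-6-{(2S)-1-[(tert-butyldiphenylsilyl)oxy]propan-2-yl}-3-methyl-1,2-dioxane-3-carbaldehyde
Conditions: NaIO4, THF/pH 7 buffer, 0 °C
Reagents that add atoms: none
Why: Glycol cleavage removes the terminal carbon as formaldehyde and leaves the aldehyde on the quaternary peroxy carbon, which has no α-hydrogen and so cannot epimerise or undergo Kornblum–DeLaMare fragmentation.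

**Step 31**
Reactants: 26 {[(4aR,8aS)-1,1,3,6-tetramethyl-1,4,4a,7,8,8a-hexahydronaphthalen-2-yl]methyl}triphenylphosphonium bromide; 42 (3S,6R)-6-{(2S)-1-[(tert-butyldiphenylsilyl)oxy]propan-2-yl}-3-methyl-1,2-dioxane-3-carbaldehyde
Product: 44 tert-butyl{(2S)-2-[(3R,6S)-6-methyl-6-{2-[(4aR,8aS)-1,1,3,6-tetramethyl-1,4,4a,7,8,8a-hexahydronaphthalen-2-yl]ethenyl}-1,2-dioxan-3-yl]propoxy}diphenylsilane (E/Z mixture), via phosphonium ylide 43 (not isolated)
Conditions: 26, NaN(SiMe3)2, THF, −78 → 0 °C; then 42, −78 °C → rt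
Reagents that add atoms: none
Why: Wittig olefination with a β-cyclogeranyl-type semi-stabilised ylide; the aldehyde is non-enolisable and activated by its α-oxygen, and the substrate has no acidic C–H β to the peroxide, so the ring should survive the basic ylide. The alkene geometry is immaterial.

**Step 32**
Reactants: 44 tert-butyl{(2S)-2-[(3R,6S)-6-methyl-6-{2-[(4aR,8aS)-1,1,3,6-tetramethyl-1,4,4a,7,8,8a-hexahydronaphthalen-2-yl]ethenyl}-1,2-dioxan-3-yl]propoxy}diphenylsilane
Product: 45 tert-butyl{(2S)-2-[(3R,6R)-6-methyl-6-{2-[(4aR,8aS)-1,1,3,6-tetramethyl-1,4,4a,7,8,8a-hexahydronaphthalen-2-yl]ethyl}-1,2-dioxan-3-yl]propoxy}diphenylsilane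
Conditions: KO2CN=NCO2K (excess, in portions), AcOH, pyridine/MeOH, 0 °C → rt
Reagents that add atoms: none
Why: Diimide reduction: concerted syn transfer of H2 is much faster to the 1,2-disubstituted alkene than to the tri- and tetrasubstituted ring alkenes and does not cleave O–O bonds. Reagent is added in portions until 44 is consumed.

**Step 33**
Reactants: 45 tert-butyl{(2S)-2-[(3R,6R)-6-methyl-6-{2-[(4aR,8aS)-1,1,3,6-tetramethyl-1,4,4a,7,8,8a-hexahydronaphthalen-2-yl]ethyl}-1,2-dioxan-3-yl]propoxy}diphenylsilane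
Product: 46 (2S)-2-[(3R,6R)-6-methyl-6-{2-[(4aR,8aS)-1,1,3,6-tetramethyl-1,4,4a,7,8,8a-hexahydronaphthalen-2-yl]ethyl}-1,2-dioxan-3-yl]propan-1-ol
Conditions: Bu4NF, AcOH (1:1), THF, rt
Reagents that add atoms: none
Why: Buffered fluoride cleavage of the silyl ether; dialkyl peroxides and both alkenes are stable to these conditions.

**Step 34**
Reactants: 46 (2S)-2-[(3R,6R)-6-methyl-6-{2-[(4aR,8aS)-1,1,3,6-tetramethyl-1,4,4a,7,8,8a-hexahydronaphthalen-2-yl]ethyl}-1,2-dioxan-3-yl]propan-1-ol
Product: 47 (2R)-2-[(3R,6R)-6-methyl-6-{2-[(4aR,8aS)-1,1,3,6-tetramethyl-1,4,4a,7,8,8a-hexahydronaphthalen-2-yl]ethyl}-1,2-dioxan-3-yl]propanoic acid (target)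
Conditions: TEMPO (20 mol %), PhI(OAc)2 (2.5 equiv), MeCN/pH 7 phosphate buffer, rt
Reagents that add atoms: water, O
Why: Oxoammonium-mediated oxidation takes the primary alcohol through the aldehyde hydrate to the acid near neutral pH. Under these conditions the transient β-peroxy aldehyde should neither eliminate nor epimerise, and alkenes and the peroxide are inert.

## Compound list

1 | methyl (S)-3-hydroxy-2-methylpropanoate | COC(=O)[C@@H](C)CO | starting material
2 | methyl (S)-3-[(tert-butyldimethylsilyl)oxy]-2-methylpropanoate | COC(=O)[C@@H](C)CO[Si](C)(C)C(C)(C)C | intermediate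
3 | (R)-3-[(tert-butyldimethylsilyl)oxy]-2-methylpropan-1-ol | OC[C@@H](C)CO[Si](C)(C)C(C)(C)C | intermediate
4 | (S)-tert-butyl(3-iodo-2-methylpropoxy)dimethylsilane | IC[C@@H](C)CO[Si](C)(C)C(C)(C)C | intermediate
5 | 2-methylbut-1-en-3-yne | C=C(C)C#C | starting material
6 | chlorobis(cyclopentadienyl)[(1E)-3-methylbuta-1,3-dien-1-yl]zirconium | C=C(C)/C=C/[Zr](Cl)(C1C=CC=C1)C1C=CC=C1 | intermediate (not isolated)
7 | (E)-1-iodo-3-methylbuta-1,3-diene | C=C(C)/C=C/I | intermediate
8 | [(2S)-3-[(tert-butyldimethylsilyl)oxy]-2-methylpropyl]zinc iodide | I[Zn]C[C@@H](C)CO[Si](C)(C)C(C)(C)C | intermediate (not isolated)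
9 | tert-butyl{[(2R,4E)-2,6-dimethylhepta-4,6-dien-1-yl]oxy}dimethylsilane | C=C(C)/C=C/C[C@@H](C)CO[Si](C)(C)C(C)(C)C | intermediate
10 | (R)-4-benzyloxazolidin-2-one | O=C1N[C@H](Cc2ccccc2)CO1 | starting material
11 | acryloyl chloride | C=CC(Cl)=O | starting material
12 | N-bromomagnesium salt of (R)-4-benzyloxazolidin-2-one | O=C1N([Mg]Br)[C@H](Cc2ccccc2)CO1 | intermediate (not isolated)
13 | (R)-3-acryloyl-4-benzyloxazolidin-2-one | C=CC(=O)N1[C@H](Cc2ccccc2)COC1=O | intermediate
14 | (R)-4-benzyl-3-{[(1S,2R)-2-{(2R)-3-[(tert-butyldimethylsilyl)oxy]-2-methylpropyl}-4-methylcyclohex-3-en-1-yl]carbonyl}oxazolidin-2-one | CC1=C[C@@H](C[C@@H](C)CO[Si](C)(C)C(C)(C)C)[C@@H](C(=O)N2[C@H](Cc3ccccc3)COC2=O)CC1 | intermediate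
15 | (1S,2R)-2-{(2R)-3-[(tert-butyldimethylsilyl)oxy]-2-methylpropyl}-N-methoxy-N,4-dimethylcyclohex-3-ene-1-carboxamide | CC1=C[C@@H](C[C@@H](C)CO[Si](C)(C)C(C)(C)C)[C@@H](C(=O)N(C)OC)CC1 | intermediate
16 | 1-[(1S,2R)-2-{(2R)-3-[(tert-butyldimethylsilyl)oxy]-2-methylpropyl}-4-methylcyclohex-3-en-1-yl]ethan-1-one | CC1=C[C@@H](C[C@@H](C)CO[Si](C)(C)C(C)(C)C)[C@@H](C(C)=O)CC1 | intermediate
17 | tert-butyldimethyl{(2R)-2-methyl-3-[(1R,6S)-3-methyl-6-(prop-1-en-2-yl)cyclohex-2-en-1-yl]propoxy}silane | CC1=C[C@@H](C[C@@H](C)CO[Si](C)(C)C(C)(C)C)[C@@H](C(C)=C)CC1 | intermediate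
18 | (2R)-2-methyl-3-[(1R,6S)-3-methyl-6-(prop-1-en-2-yl)cyclohex-2-en-1-yl]propan-1-ol | CC1=C[C@@H](C[C@@H](C)CO)[C@@H](C(C)=C)CC1 | intermediate
19 | (2R)-2-methyl-3-[(1R,6S)-3-methyl-6-(prop-1-en-2-yl)cyclohex-2-en-1-yl]propanal | CC1=C[C@@H](C[C@@H](C)C=O)[C@@H](C(C)=C)CC1 | intermediate
20 | (3R,4aR,8aS)-1,1,3,6-tetramethyl-1,2,3,4,4a,7,8,8a-octahydronaphthalen-2-ol (C2 epimers, centre left undefined) | CC1=C[C@H]2C[C@@H](C)C(O)C(C)(C)[C@H]2CC1 | intermediate
21 | (3R,4aR,8aS)-1,1,3,6-tetramethyl-3,4,4a,7,8,8a-hexahydronaphthalen-2(1H)-one | CC1=C[C@H]2C[C@@H](C)C(=O)C(C)(C)[C@H]2CC1 | intermediate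
22 | potassium (4aR,8aS)-1,1,3,6-tetramethyl-1,4,4a,7,8,8a-hexahydronaphthalen-2-olate | CC1=C[C@H]2CC(C)=C([O-])C(C)(C)[C@H]2CC1.[K+] | intermediate (not isolated)
23 | (4aR,8aS)-1,1,3,6-tetramethyl-1,4,4a,7,8,8a-hexahydronaphthalen-2-yl trifluoromethanesulfonate | CC1=C[C@H]2CC(C)=C(OS(=O)(=O)C(F)(F)F)C(C)(C)[C@H]2CC1 | intermediate
24 | methyl (4aR,8aS)-1,1,3,6-tetramethyl-1,4,4a,7,8,8a-hexahydronaphthalene-2-carboxylate | CC1=C[C@H]2CC(C)=C(C(=O)OC)C(C)(C)[C@H]2CC1 | intermediate
25 | [(4aR,8aS)-1,1,3,6-tetramethyl-1,4,4a,7,8,8a-hexahydronaphthalen-2-yl]methanol | CC1=C[C@H]2CC(C)=C(CO)C(C)(C)[C@H]2CC1 | intermediate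
26 | {[(4aR,8aS)-1,1,3,6-tetramethyl-1,4,4a,7,8,8a-hexahydronaphthalen-2-yl]methyl}triphenylphosphonium bromide | CC1=C[C@H]2CC(C)=C(C[P+](c3ccccc3)(c3ccccc3)c3ccccc3)C(C)(C)[C@H]2CC1.[Br-] | intermediate
27 | geraniol | CC(C)=CCC/C(C)=C/CO | starting material
28 | tert-butyl{[(2E)-3,7-dimethylocta-2,6-dien-1-yl]oxy}dimethylsilane | CC(C)=CCC/C(C)=C/CO[Si](C)(C)C(C)(C)C | intermediate
29 | tert-butyl{[(2E)-5-(3,3-dimethyloxiran-2-yl)-3-methylpent-2-en-1-yl]oxy}dimethylsilane (racemic at the oxirane carbon) | CC1(C)OC1CC/C(C)=C/CO[Si](C)(C)C(C)(C)C | intermediate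
30 | (6E)-8-[(tert-butyldimethylsilyl)oxy]-2,6-dimethyloct-6-ene-2,3-diol (racemic at C3) | CC(C)(O)C(O)CC/C(C)=C/CO[Si](C)(C)C(C)(C)C | intermediate (not isolated)
31 | (4E)-6-[(tert-butyldimethylsilyl)oxy]-4-methylhex-4-enal | O=CCC/C(C)=C/CO[Si](C)(C)C(C)(C)C | intermediate
32 | (R)-4-benzyl-3-propionyloxazolidin-2-one | CCC(=O)N1[C@H](Cc2ccccc2)COC1=O | starting material
33 | (Z)-dibutylboron enolate of 32 | C/C=C(\OB(CCCC)CCCC)N1[C@H](Cc2ccccc2)COC1=O | intermediate (not isolated)
34 | (R)-4-benzyl-3-{(2R,3S,6E)-8-[(tert-butyldimethylsilyl)oxy]-3-hydroxy-2,6-dimethyloct-6-enoyl}oxazolidin-2-one | O=C(N1[C@H](Cc2ccccc2)COC1=O)[C@H](C)[C@@H](O)CC/C(C)=C/CO[Si](C)(C)C(C)(C)C | intermediate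
35 | (2S,3S,6E)-8-[(tert-butyldimethylsilyl)oxy]-2,6-dimethyloct-6-ene-1,3-diol | OC[C@H](C)[C@@H](O)CC/C(C)=C/CO[Si](C)(C)C(C)(C)C | intermediate
36 | (2S,3S,6E)-8-[(tert-butyldimethylsilyl)oxy]-1-[(tert-butyldiphenylsilyl)oxy]-2,6-dimethyloct-6-en-3-ol | CC(C)(C)[Si](c1ccccc1)(c1ccccc1)OC[C@H](C)[C@@H](O)CC/C(C)=C/CO[Si](C)(C)C(C)(C)C | intermediate
37 | (2S,3S,6E)-8-[(tert-butyldimethylsilyl)oxy]-1-[(tert-butyldiphenylsilyl)oxy]-2,6-dimethyloct-6-en-3-yl methanesulfonate | CC(C)(C)[Si](c1ccccc1)(c1ccccc1)OC[C@H](C)[C@@H](OS(C)(=O)=O)CC/C(C)=C/CO[Si](C)(C)C(C)(C)C | intermediate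
38 | (2S,3S,6E)-1-[(tert-butyldiphenylsilyl)oxy]-8-hydroxy-2,6-dimethyloct-6-en-3-yl methanesulfonate | CC(C)(C)[Si](c1ccccc1)(c1ccccc1)OC[C@H](C)[C@@H](OS(C)(=O)=O)CC/C(C)=C/CO | intermediate
39 | (2S,3S)-1-[(tert-butyldiphenylsilyl)oxy]-5-[(2R,3R)-3-(hydroxymethyl)-2-methyloxiran-2-yl]-2-methylpentan-3-yl methanesulfonate | CC(C)(C)[Si](c1ccccc1)(c1ccccc1)OC[C@H](C)[C@@H](OS(C)(=O)=O)CC[C@@]2(C)O[C@@H]2CO | intermediate
40 | (2S,3S,6S,7R)-1-[(tert-butyldiphenylsilyl)oxy]-6-hydroperoxy-7,8-dihydroxy-2,6-dimethyloctan-3-yl methanesulfonate | CC(C)(C)[Si](c1ccccc1)(c1ccccc1)OC[C@H](C)[C@@H](OS(C)(=O)=O)CC[C@](C)(OO)[C@H](O)CO | intermediate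
41 | (1R)-1-[(3S,6R)-6-{(2S)-1-[(tert-butyldiphenylsilyl)oxy]propan-2-yl}-3-methyl-1,2-dioxan-3-yl]ethane-1,2-diol | CC(C)(C)[Si](c1ccccc1)(c1ccccc1)OC[C@H](C)[C@H]2CC[C@@](C)([C@H](O)CO)OO2 | intermediate
42 | (3S,6R)-6-{(2S)-1-[(tert-butyldiphenylsilyl)oxy]propan-2-yl}-3-methyl-1,2-dioxane-3-carbaldehyde | CC(C)(C)[Si](c1ccccc1)(c1ccccc1)OC[C@H](C)[C@H]2CC[C@@](C)(C=O)OO2 | intermediate
43 | {[(4aR,8aS)-1,1,3,6-tetramethyl-1,4,4a,7,8,8a-hexahydronaphthalen-2-yl]methylidene}triphenylphosphorane | CC1=C[C@H]2CC(C)=C(C=P(c3ccccc3)(c3ccccc3)c3ccccc3)C(C)(C)[C@H]2CC1 | intermediate (not isolated)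
44 | tert-butyl{(2S)-2-[(3R,6S)-6-methyl-6-{2-[(4aR,8aS)-1,1,3,6-tetramethyl-1,4,4a,7,8,8a-hexahydronaphthalen-2-yl]ethenyl}-1,2-dioxan-3-yl]propoxy}diphenylsilane (E/Z mixture) | CC1=C[C@H]2CC(C)=C(C=C[C@]3(C)CC[C@H]([C@@H](C)CO[Si](c4ccccc4)(c4ccccc4)C(C)(C)C)OO3)C(C)(C)[C@H]2CC1 | intermediate
45 | tert-butyl{(2S)-2-[(3R,6R)-6-methyl-6-{2-[(4aR,8aS)-1,1,3,6-tetramethyl-1,4,4a,7,8,8a-hexahydronaphthalen-2-yl]ethyl}-1,2-dioxan-3-yl]propoxy}diphenylsilane | CC1=C[C@H]2CC(C)=C(CC[C@]3(C)CC[C@H]([C@@H](C)CO[Si](c4ccccc4)(c4ccccc4)C(C)(C)C)OO3)C(C)(C)[C@H]2CC1 | intermediate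
46 | (2S)-2-[(3R,6R)-6-methyl-6-{2-[(4aR,8aS)-1,1,3,6-tetramethyl-1,4,4a,7,8,8a-hexahydronaphthalen-2-yl]ethyl}-1,2-dioxan-3-yl]propan-1-ol | CC1=C[C@H]2CC(C)=C(CC[C@]3(C)CC[C@H]([C@@H](C)CO)OO3)C(C)(C)[C@H]2CC1 | intermediate
47 | (2R)-2-[(3R,6R)-6-methyl-6-{2-[(4aR,8aS)-1,1,3,6-tetramethyl-1,4,4a,7,8,8a-hexahydronaphthalen-2-yl]ethyl}-1,2-dioxan-3-yl]propanoic acid | CC1=C[C@H]2CC(C)=C(CC[C@]3(C)CC[C@H]([C@@H](C)C(=O)O)OO3)C(C)(C)[C@H]2CC1 | target

## Step count and least certain steps

Total: 34 steps. Longest linear sequence: 20 steps (steps 1–3, 5, 7–18, 31–34, from 1 to 47). The dioxane branch (steps 19–30) is 12 steps and joins at step 31.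

**Step 7 (key step).** The most likely failure is Lewis-acid-induced oligomerisation of diene 9, or incomplete endo and facial discrimination if the reaction has to be warmed to reach conversion with this more hindered diene. Fallback: the auxiliary is replaced by catalyst control. Diene 9 is combined with 2,2,2-trifluoroethyl acrylate under a triflimide-activated, diphenylprolinol-derived oxazaborolidinium catalyst, in the enantiomeric series that its established facial model assigns to the required acrylate face. This gives 2,2,2-trifluoroethyl (1S,2R)-2-{(2R)-3-[(tert-butyldimethylsilyl)oxy]-2-methylpropyl}-4-methylcyclohex-3-ene-1-carboxylate F1. MeNH(OMe)·HCl/i-PrMgCl then converts F1 into Weinreb amide 15, where the route is rejoined.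

**Step 13.** The radical addition to the aldehyde is reversible, so β-scission of the alkoxy radical could divert material to simple reduction of the isopropenyl group. Silane reduction of the aldehyde and hydrogen-atom transfer to the ring A alkene are further drains. Fallback: the acceptor is changed to a nitrile, which captures the radical irreversibly and gives the ketone directly. Aldehyde 19 is condensed with hydroxylamine to (2R)-2-methyl-3-[(1R,6S)-3-methyl-6-(prop-1-en-2-yl)cyclohex-2-en-1-yl]propanal oxime F2, and this is dehydrated to (2R)-2-methyl-3-[(1R,6S)-3-methyl-6-(prop-1-en-2-yl)cyclohex-2-en-1-yl]propanenitrile F3. Cyclisation of F3 with Fe(acac)3/PhSiH3 and hydrolysis of the imine on work-up returns ketone 21, bypassing 20 and step 14.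

**Step 28.** The opening at the tertiary carbon has carbocation character, so partial loss of stereochemical fidelity at the future C6' (a separable diastereomer, since two other centres are fixed) or acid-induced rearrangement of the epoxy alcohol is the main danger. Fallback: the roles of the two C–O bond formations are exchanged, so the tertiary centre is attacked intramolecularly. Epoxy mesylate 39 is treated with 2-methoxyprop-2-yl hydroperoxide and CsOH in DMF, which displaces the mesylate with inversion to give (2R,3R)-configured epoxide (2S,3R)-1-[(tert-butyldiphenylsilyl)oxy]-5-[3-(hydroxymethyl)-2-methyloxiran-2-yl]-3-[(2-methoxypropan-2-yl)peroxy]-2-methylpentane F4. Mild acid releases the free secondary hydroperoxide F5, which opens the epoxide at the tertiary carbon in a 6-exo mode with inversion. The product is dioxane diol 41, so step 29 is bypassed as well.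

**Step 31.** Addition of the hindered, semi-stabilised ylide 43 to the α-quaternary aldehyde may be slow, leaving the peroxide exposed to a basic ylide. The diene product must then be reduced at one alkene out of three, which may need forcing. Fallback: the link is made as an sp2–sp3 bond with no alkene to reduce. Aldehyde 42 is methylenated with Ph3P=CH2 to tert-butyl{(2S)-2-[(3R,6S)-6-ethenyl-6-methyl-1,2-dioxan-3-yl]propoxy}diphenylsilane F6. Hydroboration with 9-borabicyclo[3.3.1]nonane gives the B-alkyl borane F7. Suzuki–Miyaura coupling of F7 with enol triflate 23 (PdCl2(dppf), K3PO4, DMF/THF/H2O) delivers 45 directly. This leaves out steps 16–18, 31 and 32.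

## Further compounds

F1 | step 7 | 2,2,2-trifluoroethyl (1S,2R)-2-{(2R)-3-[(tert-butyldimethylsilyl)oxy]-2-methylpropyl}-4-methylcyclohex-3-ene-1-carboxylate | CC1=C[C@@H](C[C@@H](C)CO[Si](C)(C)C(C)(C)C)[C@@H](C(=O)OCC(F)(F)F)CC1
F2 | step 13 | (2R)-2-methyl-3-[(1R,6S)-3-methyl-6-(prop-1-en-2-yl)cyclohex-2-en-1-yl]propanal oxime | CC1=C[C@@H](C[C@@H](C)C=NO)[C@@H](C(C)=C)CC1
F3 | step 13 | (2R)-2-methyl-3-[(1R,6S)-3-methyl-6-(prop-1-en-2-yl)cyclohex-2-en-1-yl]propanenitrile | CC1=C[C@@H](C[C@@H](C)C#N)[C@@H](C(C)=C)CC1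
F4 | step 28 | tert-butyl{(2S,3R)-5-[(2R,3R)-3-(hydroxymethyl)-2-methyloxiran-2-yl]-3-[(2-methoxypropan-2-yl)peroxy]-2-methylpentyloxy}diphenylsilane | CC(C)(C)[Si](c1ccccc1)(c1ccccc1)OC[C@H](C)[C@H](OOC(C)(C)OC)CC[C@@]2(C)O[C@@H]2CO
F5 | step 28 | [(2R,3R)-3-{(3R,4S)-5-[(tert-butyldiphenylsilyl)oxy]-3-hydroperoxy-4-methylpentyl}-3-methyloxiran-2-yl]methanol | CC(C)(C)[Si](c1ccccc1)(c1ccccc1)OC[C@H](C)[C@H](OO)CC[C@@]2(C)O[C@@H]2CO
F6 | step 31 | tert-butyl{(2S)-2-[(3R,6S)-6-ethenyl-6-methyl-1,2-dioxan-3-yl]propoxy}diphenylsilane | CC(C)(C)[Si](c1ccccc1)(c1ccccc1)OC[C@H](C)[C@H]2CC[C@@](C)(C=C)OO2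
F7 | step 31 | 9-{2-[(3R,6R)-6-{(2S)-1-[(tert-butyldiphenylsilyl)oxy]propan-2-yl}-3-methyl-1,2-dioxan-3-yl]ethyl}-9-borabicyclo[3.3.1]nonane | CC(C)(C)[Si](c1ccccc1)(c1ccccc1)OC[C@H](C)[C@H]2CC[C@@](C)(CCB3C4CCCC3CCC4)OO2
A1 | alternative 1 | (4aR,8aS)-1,1,3,6-tetramethyl-1,4,4a,7,8,8a-hexahydronaphthalen-2-yl trifluoromethanesulfonate | CC1=C[C@H]2CC(C)=C(OS(=O)(=O)C(F)(F)F)C(C)(C)[C@H]2CC1
A2 | alternative 1 | 1,3,3-trimethyl-2-(prop-1-en-2-yl)bicyclo[2.2.2]oct-5-en-2-ol (isopropenyl syn to the C5=C6 bridge; enantiomer leading to the 4aR,8aS series) | CC(=C)[C@]1(O)C(C)(C)[C@@H]2C=C[C@@]1(C)CC2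
A3 | alternative 1 | 1,3,3-trimethylbicyclo[2.2.2]oct-5-en-2-one (same enantiomeric series as A2) | O=C1C(C)(C)[C@@H]2C=C[C@@]1(C)CC2
A4 | alternative 2 | [(4aR,8aS)-1,1,3,6-tetramethyl-1,4,4a,7,8,8a-hexahydronaphthalen-2-yl]methyl acetate | CC1=C[C@H]2CC(C)=C(COC(C)=O)C(C)(C)[C@H]2CC1
A5 | alternative 2 | (2E,5E)-7-hydroxy-3,7,11-trimethyldodeca-2,5,10-trien-1-yl acetate (racemic carbinol) | CC(C)=CCCC(C)(O)/C=C/C/C(C)=C/COC(C)=O
A6 | alternative 3 | cis-fused 5-[(tert-butyldimethylsilyl)oxy]-2-[(methoxymethoxy)methyl]-1,1,3,6-tetramethyl-4a,5,8,8a-tetrahydronaphthalen-4(1H)-one | CC1=CC[C@H]2[C@@H]([C@@H]1O[Si](C)(C)C(C)(C)C)C(=O)C(C)=C(COCOC)C2(C)C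
A7 | alternative 3 | 3-[(methoxymethoxy)methyl]-2,4,4-trimethylcyclohexa-2,5-dien-1-one | CC1=C(COCOC)C(C)(C)C=CC1=O
A8 | alternative 3 | tert-butyldimethyl{[(1E)-2-methylbuta-1,3-dien-1-yl]oxy}silane | C=C/C(C)=C/O[Si](C)(C)C(C)(C)C
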